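**Retrosynthetic overview**
1. Target ⇒ the 3'-OH of ring B goes in last (lithiation of the only C–H between two OMe groups, borylation/oxidation), together with release of the 7-OH.
2. The pyran ring (the only ring that is made) ⇒ one electrochemical step on an open-chain secondary alcohol: anodic phosphine activation, 1,2-shift of the ring-B aryl from C4 to C3 with inversion, and Friedel–Crafts closure of ring A onto C4 (forms C3–C1' and C4–C4a).
3. The alcohol ⇒ 2,4,5-trimethoxyphenyl Grignard + (S)-aryl glycidyl ether, opened at the epoxide CH2.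
4. The glycidyl ether ⇒ 2-methoxyresorcinol + bought (S)-glycidyl nosylate, which supplies the single stereocenter; rings A and B are bought as arenes.

Assumption: CIP analysis of the given SMILES gives the (3S)-isoflavan; (S)-glycidyl 3-nitrobenzenesulfonate is taken as the cheap bought source of that stereocenter.

**Step 1**
Reactants: 1 2-methoxybenzene-1,3-diol; 2 (2S)-oxiran-2-ylmethyl 3-nitrobenzenesulfonate
Product: 3 2-methoxy-3-{[(2S)-oxiran-2-yl]methoxy}phenol
Conditions: 1 (3 equiv, excess recovered), K2CO3 (1.2 equiv), DMF, rt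
Reagents that add atoms: none
Why: Williamson ether synthesis in which the phenoxide displaces the primary nosylate directly (SN2 at CH2, faster than epoxide opening), so the bought stereocenter is untouched and the (S)-glycidyl ether results, while the excess of the symmetric diol suppresses bis-alkylation.

**Step 2**
Reactants: 3 2-methoxy-3-{[(2S)-oxiran-2-yl]methoxy}phenol
Product: 4 {2-methoxy-3-[(2S)-oxiran-2-ylmethoxy]phenoxy}tri(propan-2-yl)silane
Conditions: TIPSCl, imidazole, DMF, rt
Reagents that add atoms: triisopropylsilyl chloride (TIPSCl), CC(C)[Si](Cl)(C(C)C)C(C)C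
Why: Standard phenol silylation gives a bulky TIPS ether that keeps ring A electron-rich for step 4, tolerates Grignard reagent, anode and n-BuLi, and leaves the epoxide and its stereocenter alone.

**Step 3**
Reactants: 4 {2-methoxy-3-[(2S)-oxiran-2-ylmethoxy]phenoxy}tri(propan-2-yl)silane; 5 1-bromo-2,4,5-trimethoxybenzene
Product: 7 (2S)-1-{2-methoxy-3-[tri(propan-2-yl)silyloxy]phenoxy}-3-(2,4,5-trimethoxyphenyl)propan-2-ol, via arylmagnesium bromide 6 (not isolated)
Conditions: 5 (1.5 equiv), Mg, LiCl, THF, rt; then 4, CuI (10 mol %), THF, −30 → 0 °C; aq. NH4Cl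
Reagents that add atoms: none
Why: Copper-catalysed Grignard opening of a terminal epoxide is an SN2 attack at the unsubstituted CH2, so the carbinol carbon keeps its configuration and becomes the (S)-alcohol.

**Step 4**
Reactants: 7 (2S)-1-{2-methoxy-3-[tri(propan-2-yl)silyloxy]phenoxy}-3-(2,4,5-trimethoxyphenyl)propan-2-ol
Product: 10 (3S)-8-methoxy-7-[tri(propan-2-yl)silyloxy]-3-(2,4,5-trimethoxyphenyl)chromane, via alkoxyphosphonium salt 8 (not isolated), via phenonium ion 9 (not isolated)
Conditions: (4-MeOC6H4)3P (1.2 equiv), nBu4NPF6, CH2Cl2/HFIP 9:1, RVC anode/Pt cathode, undivided cell, ca. +0.85 V vs SCE, 2 F per mol phosphine, 0 °C; then 35 °C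
Reagents that add atoms: none
Why: Proposed new method: anodic two-electron oxidation of the electron-rich triarylphosphine (expected to oxidise ca. 0.2–0.3 V below the trimethoxyarene) in the presence of alcohol 7 gives alkoxyphosphonium 8 in a medium free of nucleophilic anions; on warming in HFIP the 2,4,5-trimethoxyphenyl group displaces Ar3P=O at C3 from the back with inversion (anchimeric assistance, phenonium ion 9), and the tethered ring A, activated ortho to the ether oxygen and para to OSi, opens the phenonium at the primary carbon C4 in a 6-endo Friedel–Crafts closure, so the aryl group ends on C3 with the bought configuration transferred as (S) and C3–C1' and C4–C4a are formed in the same operation; the closest known reactions are the anodic generation of alkoxyphosphonium salts from phosphines and alcohols (electrochemical Mitsunobu/Appel-type activation), phenonium-ion Friedel–Crafts alkylation with β-aryl alcohols in HFIP, and the 6-endo epoxide–arene cyclisation of aryl glycidyl ethers to chroman-3-ols.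

**Step 5**
Reactants: 10 (3S)-8-methoxy-7-[tri(propan-2-yl)silyloxy]-3-(2,4,5-trimethoxyphenyl)chromane
Product: 14 (3S)-3-(3-hydroxy-2,4,5-trimethoxyphenyl)-8-methoxychroman-7-ol, via aryllithium 11 (not isolated), via arylboronic ester 12 (not isolated), via silyl-protected phenol 13 (not isolated)
Conditions: nBuLi (1.3 equiv), TMEDA, THF, 0 °C; B(OMe)3, −78 °C → rt; AcOH, 30% H2O2, 0 °C → rt; then TBAF, THF, rt
Reagents that add atoms: hydrogen peroxide, OO
Why: Directed ortho-lithiation takes the only aryl C–H flanked by two methoxy groups (as in 1,2,4,5-tetramethoxybenzene; the bulky OTIPS group is a poor director), borylation and peroxide oxidation (boron-to-oxygen 1,2-shift) turn it into the phenol and fluoride removes the silyl ether, while the non-acidic C3–H stereocenter is not touched.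

**Compound list**
1 | 2-methoxybenzene-1,3-diol (2-methoxyresorcinol) | COc1c(O)cccc1O | starting material
2 | (2S)-oxiran-2-ylmethyl 3-nitrobenzenesulfonate ((S)-glycidyl nosylate) | O=S(=O)(OC[C@@H]1CO1)c1cccc([N+](=O)[O-])c1 | starting material
3 | 2-methoxy-3-{[(2S)-oxiran-2-yl]methoxy}phenol | COc1c(O)cccc1OC[C@@H]1CO1 | intermediate
4 | {2-methoxy-3-[(2S)-oxiran-2-ylmethoxy]phenoxy}tri(propan-2-yl)silane | COc1c(O[Si](C(C)C)(C(C)C)C(C)C)cccc1OC[C@@H]1CO1 | intermediate
5 | 1-bromo-2,4,5-trimethoxybenzene | COc1cc(OC)c(Br)cc1OC | starting material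
6 | (2,4,5-trimethoxyphenyl)magnesium bromide | COc1cc(OC)c([Mg]Br)cc1OC | intermediate
7 | (2S)-1-{2-methoxy-3-[tri(propan-2-yl)silyloxy]phenoxy}-3-(2,4,5-trimethoxyphenyl)propan-2-ol | COc1c(O[Si](C(C)C)(C(C)C)C(C)C)cccc1OC[C@@H](O)Cc1cc(OC)c(OC)cc1OC | intermediate
8 | {[(2S)-1-{2-methoxy-3-[tri(propan-2-yl)silyloxy]phenoxy}-3-(2,4,5-trimethoxyphenyl)propan-2-yl]oxy}tris(4-methoxyphenyl)phosphonium hexafluorophosphate | COc1c(O[Si](C(C)C)(C(C)C)C(C)C)cccc1OC[C@@H](O[P+](c1ccc(OC)cc1)(c1ccc(OC)cc1)c1ccc(OC)cc1)Cc1cc(OC)c(OC)cc1OC.F[P-](F)(F)(F)(F)F | intermediate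
9 | phenonium ion (spiro[2.5]octadienyl cation, drawn as the 4-methoxy oxocarbenium form; cyclopropane carbon bearing the aryloxymethyl group is (S)), hexafluorophosphate | COc1c(O[Si](C(C)C)(C(C)C)C(C)C)cccc1OC[C@H]1CC12C=C(OC)C(=[O+]C)C=C2OC.F[P-](F)(F)(F)(F)F | intermediate
10 | (3S)-8-methoxy-7-[tri(propan-2-yl)silyloxy]-3-(2,4,5-trimethoxyphenyl)chromane | COc1cc([C@H]2COc3c(ccc(O[Si](C(C)C)(C(C)C)C(C)C)c3OC)C2)c(OC)cc1OC | intermediate
11 | 3'-lithio derivative of 10 (lithium between the 2'- and 4'-methoxy groups) | COc1cc([C@H]2COc3c(ccc(O[Si](C(C)C)(C(C)C)C(C)C)c3OC)C2)c(OC)c([Li])c1OC | intermediate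
12 | dimethyl 3'-boronate of 10 | COc1cc([C@H]2COc3c(ccc(O[Si](C(C)C)(C(C)C)C(C)C)c3OC)C2)c(OC)c(B(OC)OC)c1OC | intermediate
13 | (3S)-3-(3-hydroxy-2,4,5-trimethoxyphenyl)-8-methoxy-7-[tri(propan-2-yl)silyloxy]chromane | COc1cc([C@H]2COc3c(ccc(O[Si](C(C)C)(C(C)C)C(C)C)c3OC)C2)c(OC)c(O)c1OC | intermediate
14 | (3S)-3-(3-hydroxy-2,4,5-trimethoxyphenyl)-8-methoxychroman-7-ol (CNP0201239.1) | COc1cc([C@H]2COc3c(ccc(O)c3OC)C2)c(OC)c(O)c1OC | target

**Totals**
Total step count: 5. Longest linear sequence: 5 steps (1/2 → 3 → 4 → 7 → 10 → 14); bromide 5 is bought and enters at step 3.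

**Three steps most likely to fail**

Step 4 (the proposed new electrochemical cyclisation). Risks are anodic oxidation of the trimethoxyarene if the potential window is too narrow, 5-exo closure at C3 to a 3-benzyl-dihydrobenzofuran, elimination from the phenonium ion, or a phosphonium salt that is too stable to ionise. The fallback uses known chemistry, sets out from 4 and comes back at 10. HFIP with catalytic TfOH effects the known 6-endo epoxide–arene cyclisation of glycidyl ether 4 to (3S)-8-methoxy-7-[tri(propan-2-yl)silyloxy]chroman-3-ol F1. Tf2O and 2,6-lutidine convert it into (3S)-8-methoxy-7-[tri(propan-2-yl)silyloxy]chroman-3-yl trifluoromethanesulfonate F2. Grignard reagent 6 under CuI catalysis (THF, −40 °C) then displaces the triflate with inversion, a cuprate-type SN2 on a secondary sulfonate, and gives 10 with the same (S) configuration.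

Step 5 (late C–H hydroxylation). Risks are lithiation at C6' or on ring A, silyl migration, or over-oxidation of the electron-rich phenol. The fallback sets out from 4 and comes back at 14 by putting the ring-B oxygen in before the coupling. Commercial 1,2,4-trimethoxybenzene F3 is lithiated at C3 (nBuLi, THF), borylated and oxidised to 2,3,6-trimethoxyphenol F4, which is tosylated to 2,3,6-trimethoxyphenyl 4-methylbenzenesulfonate F5. NBS in MeCN should brominate para to the 2-methoxy group, giving 5-bromo-2,3,6-trimethoxyphenyl 4-methylbenzenesulfonate F6; the selectivity is expected but not certain, so any regioisomer is removed by chromatography. Mg/LiCl insertion gives [2,4,5-trimethoxy-3-(tosyloxy)phenyl]magnesium bromide F7, which opens epoxide 4 as in step 3 to (2S)-1-{2-methoxy-3-[tri(propan-2-yl)silyloxy]phenoxy}-3-[2,4,5-trimethoxy-3-(tosyloxy)phenyl]propan-2-ol F8. The electrolysis of step 4 then gives (3S)-8-methoxy-7-[tri(propan-2-yl)silyloxy]-3-[2,4,5-trimethoxy-3-(tosyloxy)phenyl]chromane F9, and KOH in MeOH/THF at 60 °C removes the tosylate and the silyl ether together to give 14.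

Step 1 (mono-alkylation of a symmetric diphenol). Risks are bis-alkylation, attack of the free phenoxide on the epoxide, and slight loss of ee if some phenoxide attacks the epoxide carbon. The fallback sets out from 1 and comes back at 4 by desymmetrising with the silyl group first. TIPSCl (0.9 equiv) and imidazole give 2-methoxy-3-[tri(propan-2-yl)silyloxy]phenol F10, and its single free phenol is alkylated with nosylate 2 (K2CO3, acetone, rt) to give 4 directly.

**Further compounds**
F1 | step 4 | (3S)-8-methoxy-7-[tri(propan-2-yl)silyloxy]chroman-3-ol | COc1c(O[Si](C(C)C)(C(C)C)C(C)C)ccc2c1OC[C@@H](O)C2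
F2 | step 4 | (3S)-8-methoxy-7-[tri(propan-2-yl)silyloxy]chroman-3-yl trifluoromethanesulfonate | COc1c(O[Si](C(C)C)(C(C)C)C(C)C)ccc2c1OC[C@@H](OS(=O)(=O)C(F)(F)F)C2
F3 | step 5 | 1,2,4-trimethoxybenzene (commercial) | COc1ccc(OC)c(OC)c1
F4 | step 5 | 2,3,6-trimethoxyphenol | COc1ccc(OC)c(OC)c1O
F5 | step 5 | 2,3,6-trimethoxyphenyl 4-methylbenzenesulfonate | COc1ccc(OC)c(OC)c1OS(=O)(=O)c1ccc(C)cc1
F6 | step 5 | 5-bromo-2,3,6-trimethoxyphenyl 4-methylbenzenesulfonate | COc1c(Br)cc(OC)c(OC)c1OS(=O)(=O)c1ccc(C)cc1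
F7 | step 5 | [2,4,5-trimethoxy-3-(tosyloxy)phenyl]magnesium bromide | COc1c([Mg]Br)cc(OC)c(OC)c1OS(=O)(=O)c1ccc(C)cc1
F8 | step 5 | (2S)-1-{2-methoxy-3-[tri(propan-2-yl)silyloxy]phenoxy}-3-[2,4,5-trimethoxy-3-(tosyloxy)phenyl]propan-2-ol | COc1c(O[Si](C(C)C)(C(C)C)C(C)C)cccc1OC[C@@H](O)Cc1cc(OC)c(OC)c(OS(=O)(=O)c2ccc(C)cc2)c1OC
F9 | step 5 | (3S)-8-methoxy-7-[tri(propan-2-yl)silyloxy]-3-[2,4,5-trimethoxy-3-(tosyloxy)phenyl]chromane | COc1cc([C@H]2COc3c(ccc(O[Si](C(C)C)(C(C)C)C(C)C)c3OC)C2)c(OC)c(OS(=O)(=O)c2ccc(C)cc2)c1OC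
F10 | step 1 | 2-methoxy-3-[tri(propan-2-yl)silyloxy]phenol | COc1c(O)cccc1O[Si](C(C)C)(C(C)C)C(C)C
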